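(The runs stem from a simulated flask on assumed constants; the scatter is artificial.)

**Same charges.** The amounts in amber, violet and teal match, and the flasks part by temperature, each stopped at 40 min.

| setting | eta | delta | amber | violet | teal |
|---|---|---|---|---|---|
| substrate | 0.050 M | 0.050 M | 0.050 M | 0.050 M | 0.050 M |
| partner | 0.50 equiv | 0.75 equiv | 1.00 equiv | 1.00 equiv | 1.00 equiv |
| capture agent | 0.050 M | 0.050 M | 0.0500 M | 0.0500 M | 0.0500 M |
| temperature | −25 °C | 10 °C | 40 °C | 10 °C | −20 °C |
| remark | run made earlier | run made earlier |  |  |  |
| time |  |  | 40 min | 40 min | 40 min |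

| run | time / min | open intermediate / % | target / % |
|---|---|---|---|
| eta | 50.0 | 0.3 | 0 |
| eta | 150 | 0.5 | 0 |
| eta | 300 | 0.8 | 0 |
| eta | 480 | 1.8 | 0 |
| eta | 600 | 2.3 | 0 |
| eta | 720 | 1.9 | 0 |
| delta | 20.0 | 10.1 | 0.3 |
| delta | 40.0 | 17.2 | 0 |
| delta | 60.0 | 21.9 | 1.0 |
| delta | 80.0 | 25.6 | 1.0 |
| delta | 120 | 28.8 | 4.2 |

(each reading ± 0.3 percentage points)

- the analysis behind the earlier runs scatters by 0.3 percentage points, standard deviation

- the best flask by amount of open intermediate, in percent of the substrate charged; "all alike" if 1.5 percentage points covers them all (amber / violet / teal / all alike)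
- amount of open intermediate at the end, in percent of the substrate charged, amber
- amount of open intermediate at the end, in percent of the substrate charged, violet
- amount of open intermediate at the end, in percent of the substrate charged, teal

**Two times.** We take the rise of c_open intermediate as first order, with c_substrate the one concentration in its rate. The delta reading at 40.0 min then gives 212 min at 10 °C. This is the filling time τ, the inverse of the first-order rate constant. The last eta reading gives 626 h at −25 °C, so the apparent activation energy reads 86.4 kJ/mol. The second time is the run itself. Delta shows the limit of the ratio of run time to τ: at 120 min, shorter than τ, the ratio gives 56.6 %, but 28.8 % is read. So we use the ratio for a run far shorter than τ.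

**Our reckoning.** Violet shares delta's temperature, so we expect about 17.2 %. Teal has τ = 274 h, which gives 0.243 %. Amber has τ = 6.30 min, shorter than the run, so the ratio gives no amount there. Watch amber's level through the run.

**The forecast.** It says “The delta run looks like second-order formation of the intermediate”. It names violet, with 18 % for amber, 22 % for violet and 0.6 % for teal, which is above ours in violet.

**The flasks.** Violet leads with 17.0 %; amber gives 2.79 % and teal 0.236 %.

    substrate ⇌ open intermediate (K = 0.760, k = 0.00390 /s, Ea = 91.0 kJ/mol, ΔH = −5.00 kJ/mol)
    partner → second intermediate (k = 0.00170 /s, Ea = 102 kJ/mol)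
    open intermediate + second intermediate → target (k = 0.0530 /M/s, Ea = 42.0 kJ/mol)
    second intermediate + capture agent → trapped intermediate (k = 0.00680 /M/s, Ea = 48.0 kJ/mol)
    open intermediate → side product (k = 0.00200 /s, Ea = 93.0 kJ/mol)
    target ⇌ isomer of the product (K = 0.200, k = 4.80 × 10⁻⁴ /s, Ea = 101 kJ/mol, ΔH = −49.0 kJ/mol)
    (constants at 40 °C)

**Amber's exit.** In amber, open intermediate fell from 10.4 % at 20.0 min to 2.79 %, in a run longer than τ = 6.30 min. Without the path to side product, amber ends at 18.5 %, the largest single effect, though not the full reason. Teal's flask run at 5 °C has τ = 410 min, which gives 9.30 %, and it holds 9.92 %.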